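Late in the run, what I watched was the substrate still free, and I reckoned it by counting turnovers.

    substrate + partner → intermediate + released group (k1 = 0.19 M⁻¹ h⁻¹)
    intermediate ⇌ isomer of the product (K2 = 2.9, k2 = 0.11 h⁻¹)
    substrate + released group ⇌ idle adduct, settled at all times (K3 = 19 M⁻¹)
    intermediate ⇌ target (K4 = 0.37, k4 = 0.30 h⁻¹)

- teal: substrate 0.10 M; partner 3.00 equiv; time 40 h
- blue: substrate 0.10 M; partner 6.00 equiv; time 40 h

- released group is meant together with its idle adduct
- what has gone from substrate into another species counts as reacted, even if it can come back
- run time (teal): 40 h

- part of the substrate that has reacted at the end, teal
- part of the substrate that has reacted at the end, blue
- what raising the equivalents of partner from its lowest to its highest value here does to the part of the substrate that has reacted (changes below 5 percentage points count as none) (it rises / no change / it falls)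

The bench rule for a partner in excess is the pseudo-first-order one: hold the partner at its charge and let the substrate fall by a factor of e per turnover. I carried one number, 2.28 for teal: the turnover count, which is the rate constant of the first step times the partner concentration times the time. That gave 89.8% reacted in teal. Blue had 4.56 turnovers, which gave 99.0%. The gap of 9.2 percentage points is wider than 5 points, so my answer on the trend was: it rises.

The rule has a border. Free substrate and idle adduct stand equal once free released group reaches the reciprocal of the binding constant, and the ratio of that to the substrate charged was 0.526, about half. Each idle adduct holds one substrate and one released group, so by the balance of the charge the reacted part at that point was 84.2%, and my counts put both flasks past it. The idle adduct pulled two ways: it took substrate off, which counts as reacted, and it left less free for the first step. I could not tell by hand which pull would win, so my figures stood as they were.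

The forecast gave 86% for teal and 95.5% for blue, with the trend it rises, saying that “Doubling the partner roughly doubles the rate late in the run”.

The simulation gave 86.2% for teal and 95.5% for blue; the trend was it rises, by 9.3 points. Blue had twice the turnovers of teal, and the extra partner was the main reason for that rise: at teal's charge, the reacted part fell from 95.5% to 86.2%. Teal itself ended 3.6 points under its count. Earlier the sign was the other way: teal read at 15 h had 0.855 turnovers, worth 57.5%, yet 64.8% had reacted, with 18.5% standing as idle adduct.

The numbers of this flask are made up; the result is computed.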